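**Retrosynthetic overview**
1. The side-chain acid is unmasked last from a primary silyl ether; the tropone comes from a cyclohepta-1,4-diene by DDQ dehydrogenation and loss of silanol.
2. The seven-membered ring is formed by a formal [4+3] cycloaddition: a rhodium vinylcarbenoid cyclopropanates a lactone-derived 2-siloxy diene, and the cis-divinylcyclopropane undergoes a [3,3] Cope shift.
3. The future dihydrofuran is carried as a spiro γ-lactone, made by opening a spiro-epoxide with a pentenoic acid dienediolate; the spiro C–O bond is set by face-selective epoxidation of an exocyclic alkene.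
4. The cyclohexane is bought as (S)-carvone: two α'-alkylations (the second anti to isopropenyl) set the quaternary centre, Mukaiyama hydration gives the tertiary alcohol, and face-selective hydrogenation sets the CHMe centre.
5. Ring order: cyclohexane (purchased), then spiro-lactone (future five-membered ring), then seven-membered ring.

Assumption: the C3 epimers of lactone 14 and any minor (E)-propenyl isomer are carried forward, because both elements are erased when the tropone forms; compounds 4, 11 and 15 are taken as commercial.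

**Route**

Step 1
Reactants: 1 (S)-carvone
Product: 3 (5S,6R)-2,6-dimethyl-5-(prop-1-en-2-yl)cyclohex-2-en-1-one, via lithium dienolate 2 (not isolated)
Conditions: LiN(iPr)2, THF, −78 °C; MeI, −78 → 0 °C
Reagents that add atoms: iodomethane (CI)
Why: Kinetic α'-deprotonation of the enone and SN2 enolate methylation give the 6-methyl ketone; the new centre (mainly trans to isopropenyl) is erased on re-enolisation in step 2.

Step 2
Reactants: 3 (5S,6R)-2,6-dimethyl-5-(prop-1-en-2-yl)cyclohex-2-en-1-one; 4 tert-butyl(3-iodopropoxy)dimethylsilane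
Product: 6 (5R,6R)-6-[3-(tert-butyldimethylsilyloxy)propyl]-2,6-dimethyl-5-(prop-1-en-2-yl)cyclohex-2-en-1-one, via lithium dienolate 5 (not isolated)
Conditions: LiN(iPr)2, THF, −78 °C; DMPU, 4, −78 °C → rt
Reagents that add atoms: none
Why: Enolate alkylation of the tetrasubstituted α'-enolate occurs on the face opposite the adjacent isopropenyl group, so the three-carbon chain ends trans and the methyl cis to it (quaternary centre R, controlled by the carvone centre).

Step 3
Reactants: 6 (5R,6R)-6-[3-(tert-butyldimethylsilyloxy)propyl]-2,6-dimethyl-5-(prop-1-en-2-yl)cyclohex-2-en-1-one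
Product: 7 (5S,6R)-6-[3-(tert-butyldimethylsilyloxy)propyl]-5-(2-hydroxypropan-2-yl)-2,6-dimethylcyclohex-2-en-1-one
Conditions: Co(acac)2 (20 mol %), PhSiH3, O2 (1 atm), THF, rt
Reagents that add atoms: dioxygen (O=O)
Why: Mukaiyama hydration (hydrogen-atom transfer, O2 trapping, Markovnikov) is selective for the electron-rich 1,1-disubstituted alkene over the enone and touches no stereocentre.

Step 4
Reactants: 7 (5S,6R)-6-[3-(tert-butyldimethylsilyloxy)propyl]-5-(2-hydroxypropan-2-yl)-2,6-dimethylcyclohex-2-en-1-one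
Product: 8 (2R,3S,6R)-2-[3-(tert-butyldimethylsilyloxy)propyl]-3-(2-hydroxypropan-2-yl)-2,6-dimethylcyclohexan-1-one
Conditions: H2 (1 atm), Pd/C (10 wt %), EtOAc, rt
Reagents that add atoms: none
Why: Heterogeneous syn-hydrogenation of the enone C=C takes place on the face opposite the pseudoaxial quaternary methyl, so the new CHMe methyl ends cis to it (new centre R) under neutral, non-epimerising conditions.

Step 5
Reactants: 8 (2R,3S,6R)-2-[3-(tert-butyldimethylsilyloxy)propyl]-3-(2-hydroxypropan-2-yl)-2,6-dimethylcyclohexan-1-one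
Product: 9 2-[(1S,2R,4R)-2-[3-(tert-butyldimethylsilyloxy)propyl]-2,4-dimethyl-3-methylidenecyclohexyl]propan-2-ol
Conditions: Zn, CH2Br2, TiCl4, THF/CH2Cl2, 0 °C → rt
Reagents that add atoms: dibromomethane (BrCBr)
Why: Takai–Lombardo methylenation is non-basic, so the hindered ketone is converted to the exocyclic alkene without epimerising the adjacent CHMe centre.

Step 6
Reactants: 9 2-[(1S,2R,4R)-2-[3-(tert-butyldimethylsilyloxy)propyl]-2,4-dimethyl-3-methylidenecyclohexyl]propan-2-ol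
Product: 10 2-[(3S,4R,5S,8R)-4-[3-(tert-butyldimethylsilyloxy)propyl]-4,8-dimethyl-1-oxaspiro[2.5]octan-5-yl]propan-2-ol
Conditions: DMDO, acetone, 0 °C
Reagents that add atoms: dimethyldioxirane (CC1(C)OO1)
Why: Dioxirane epoxidation of the exocyclic alkene occurs on the face anti to the two flanking ring methyls and the hydroxyisopropyl group, which fixes the spiro C–O bond trans to them (spiro centre S).

Step 7
Reactants: 10 2-[(3S,4R,5S,8R)-4-[3-(tert-butyldimethylsilyloxy)propyl]-4,8-dimethyl-1-oxaspiro[2.5]octan-5-yl]propan-2-ol; 11 (E)-pent-2-enoic acid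
Product: 14 (5S,6R,7S,10R)-6-[3-(tert-butyldimethylsilyloxy)propyl]-7-(2-hydroxypropan-2-yl)-6,10-dimethyl-3-[(Z)-prop-1-enyl]-1-oxaspiro[4.5]decan-2-one (C3 epimers), via dilithium dienediolate 12 (not isolated), via hydroxy acid 13 (not isolated)
Conditions: 11 (3 equiv), LiN(iPr)2 (6 equiv), THF, −78 → 0 °C; 10, 0 → 50 °C; 1 M HCl work-up; TsOH·H2O (cat.), CH2Cl2, rt
Reagents that add atoms: none
Why: The acid dienediolate attacks through its α-carbon at the epoxide CH2 (SN2 epoxide opening, spiro C–O bond untouched, deconjugated alkene expected Z), and the γ-hydroxy acid lactonises by acyl substitution with retention at the spiro centre.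

Step 8
Reactants: 15 methyl 3-oxopentanoate
Product: 16 methyl 2-diazo-3-oxopentanoate
Conditions: 4-acetamidobenzenesulfonyl azide, Et3N, MeCN, 0 °C → rt
Reagents that add atoms: 4-acetamidobenzenesulfonyl azide (CC(=O)Nc1ccc(cc1)S(=O)(=O)N=[N+]=[N-])
Why: Regitz diazo transfer to the active methylene of the β-keto ester.

Step 9
Reactants: 16 methyl 2-diazo-3-oxopentanoate
Product: 17 methyl (3Z)-3-(tert-butyldimethylsilyloxy)-2-diazopent-3-enoate
Conditions: TBSOTf, Et3N, CH2Cl2, 0 °C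
Reagents that add atoms: tert-butyldimethylsilyl trifluoromethanesulfonate (CC(C)(C)[Si](C)(C)OS(=O)(=O)C(F)(F)F)
Why: Soft enolisation and O-silylation of the diazo keto ester give the (Z)-siloxyvinyl diazoacetate, the vinylcarbenoid precursor.

Step 10
Reactants: 14 (5S,6R,7S,10R)-6-[3-(tert-butyldimethylsilyloxy)propyl]-7-(2-hydroxypropan-2-yl)-6,10-dimethyl-3-[(Z)-prop-1-enyl]-1-oxaspiro[4.5]decan-2-one
Product: 19 (5S,6R,7S,10R)-6-[3-(tert-butyldimethylsilyloxy)propyl]-6,10-dimethyl-3-[(Z)-prop-1-enyl]-2-(trimethylsilyloxy)-7-[2-(trimethylsilyloxy)propan-2-yl]-1-oxaspiro[4.5]dec-2-ene, via dilithium alkoxide dienolate 18 (not isolated)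
Conditions: LiN(iPr)2 (2.3 equiv), THF, −78 °C; TMSCl (3 equiv), −78 °C → rt; hexane, filter, used crude
Reagents that add atoms: chlorotrimethylsilane (C[Si](C)(C)Cl)
Why: α-Deprotonation of the β,γ-unsaturated lactone and O-silylation give the 2-siloxy diene (silyl ketene acetal formation) while the tertiary alcohol is capped as its trimethylsilyl ether; no ring stereocentre is affected.

Step 11
Reactants: 19 (5S,6R,7S,10R)-6-[3-(tert-butyldimethylsilyloxy)propyl]-6,10-dimethyl-3-[(Z)-prop-1-enyl]-2-(trimethylsilyloxy)-7-[2-(trimethylsilyloxy)propan-2-yl]-1-oxaspiro[4.5]dec-2-ene; 17 methyl (3Z)-3-(tert-butyldimethylsilyloxy)-2-diazopent-3-enoate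
Product: 21 methyl (1S,2R,3S,6R)-7'-(tert-butyldimethylsilyloxy)-2-[3-(tert-butyldimethylsilyloxy)propyl]-2,5',6,8'-tetramethyl-8a'-(trimethylsilyloxy)-3-[2-(trimethylsilyloxy)propan-2-yl]-3',5',8',8a'-tetrahydrospiro[cyclohexane-1,2'-cyclohepta[b]furan]-6'-carboxylate (mixture at C5', C8', C8a'), via divinylcyclopropane 20 (not isolated)
Conditions: Rh2(OPiv)4 (1 mol %), hexanes, reflux, slow addition of 17 (1.5 equiv); filter through neutral alumina
Reagents that add atoms: none
Why: Tandem cyclopropanation/Cope rearrangement (formal [4+3] cycloaddition): the rhodium vinylcarbenoid cyclopropanates the distal cis-propenyl alkene at the nucleophilic diene terminus, and the cis-divinylcyclopropane undergoes a boat [3,3]-sigmatropic shift to the cyclohepta-1,4-diene; the three new ring centres are unselective and are erased in step 12.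

Step 12
Reactants: 21 methyl (1S,2R,3S,6R)-7'-(tert-butyldimethylsilyloxy)-2-[3-(tert-butyldimethylsilyloxy)propyl]-2,5',6,8'-tetramethyl-8a'-(trimethylsilyloxy)-3-[2-(trimethylsilyloxy)propan-2-yl]-3',5',8',8a'-tetrahydrospiro[cyclohexane-1,2'-cyclohepta[b]furan]-6'-carboxylate
Product: 23 methyl (1S,2R,3S,6R)-2-(3-hydroxypropyl)-3-(2-hydroxypropan-2-yl)-2,5',6,8'-tetramethyl-7'-oxo-3'H,7'H-spiro[cyclohexane-1,2'-cyclohepta[b]furan]-6'-carboxylate, via dienone silyl ketal 22 (not isolated)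
Conditions: DDQ (1.2 equiv), CH2Cl2, 0 °C → rt; HF·pyridine, THF, 0 °C → rt
Reagents that add atoms: none
Why: DDQ dehydrogenation (hydride abstraction at the doubly allylic CH next to the silyl enol ether) gives the dienone, and acidic fluoride then eliminates silanol from the mixed ketal to aromatise to the tropone and cleaves the silyl ethers; the spiro centre is not ionised.

Step 13
Reactants: 23 methyl (1S,2R,3S,6R)-2-(3-hydroxypropyl)-3-(2-hydroxypropan-2-yl)-2,5',6,8'-tetramethyl-7'-oxo-3'H,7'H-spiro[cyclohexane-1,2'-cyclohepta[b]furan]-6'-carboxylate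
Product: 25 3-[(1S,2R,3S,6R)-3-(2-hydroxypropan-2-yl)-6'-(methoxycarbonyl)-2,5',6,8'-tetramethyl-7'-oxo-3'H,7'H-spiro[cyclohexane-1,2'-cyclohepta[b]furan]-2-yl]propanoic acid (target), via aldehyde 24 (not isolated)
Conditions: TEMPO (20 mol %), PhI(OAc)2 (2.5 equiv), MeCN/H2O, rt
Reagents that add atoms: water (O)
Why: Oxoammonium (TEMPO) oxidation takes the primary alcohol through the aldehyde hydrate to the acid and leaves the tertiary alcohol, methyl ester and tropone untouched.

**Compound list**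

1 | (S)-carvone | O=C1C(C)=CC[C@H](C(C)=C)C1 | starting material
2 | lithium dienolate of 1 | [Li+].[O-]C1=C[C@@H](C(C)=C)CC=C1C | intermediate (not isolated)
3 | (5S,6R)-2,6-dimethyl-5-(prop-1-en-2-yl)cyclohex-2-en-1-one | O=C1C(C)=CC[C@H](C(C)=C)[C@H]1C | intermediate
4 | tert-butyl(3-iodopropoxy)dimethylsilane | CC(C)(C)[Si](C)(C)OCCCI | starting material
5 | lithium dienolate of 3 | [Li+].[O-]C1=C(C)[C@@H](C(C)=C)CC=C1C | intermediate (not isolated)
6 | (5R,6R)-6-[3-(tert-butyldimethylsilyloxy)propyl]-2,6-dimethyl-5-(prop-1-en-2-yl)cyclohex-2-en-1-one | O=C1C(C)=CC[C@H](C(C)=C)[C@@]1(C)CCCO[Si](C)(C)C(C)(C)C | intermediate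
7 | (5S,6R)-6-[3-(tert-butyldimethylsilyloxy)propyl]-5-(2-hydroxypropan-2-yl)-2,6-dimethylcyclohex-2-en-1-one | O=C1C(C)=CC[C@H](C(C)(C)O)[C@@]1(C)CCCO[Si](C)(C)C(C)(C)C | intermediate
8 | (2R,3S,6R)-2-[3-(tert-butyldimethylsilyloxy)propyl]-3-(2-hydroxypropan-2-yl)-2,6-dimethylcyclohexan-1-one | O=C1[C@H](C)CC[C@H](C(C)(C)O)[C@@]1(C)CCCO[Si](C)(C)C(C)(C)C | intermediate
9 | 2-[(1S,2R,4R)-2-[3-(tert-butyldimethylsilyloxy)propyl]-2,4-dimethyl-3-methylidenecyclohexyl]propan-2-ol | C=C1[C@H](C)CC[C@H](C(C)(C)O)[C@@]1(C)CCCO[Si](C)(C)C(C)(C)C | intermediate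
10 | 2-[(3S,4R,5S,8R)-4-[3-(tert-butyldimethylsilyloxy)propyl]-4,8-dimethyl-1-oxaspiro[2.5]octan-5-yl]propan-2-ol | C1O[C@]12[C@H](C)CC[C@H](C(C)(C)O)[C@@]2(C)CCCO[Si](C)(C)C(C)(C)C | intermediate
11 | (E)-pent-2-enoic acid | CC/C=C/C(=O)O | starting material
12 | dilithium (3Z)-penta-1,3-diene-1,1-diolate | [Li+].[Li+].[O-]C([O-])=C/C=C\C | intermediate (not isolated)
13 | (3Z)-2-{[(1S,2R,3S,6R)-2-[3-(tert-butyldimethylsilyloxy)propyl]-1-hydroxy-3-(2-hydroxypropan-2-yl)-2,6-dimethylcyclohexyl]methyl}pent-3-enoic acid | OC(=O)C(/C=C\C)C[C@]1(O)[C@H](C)CC[C@H](C(C)(C)O)[C@@]1(C)CCCO[Si](C)(C)C(C)(C)C | intermediate (not isolated)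
14 | (5S,6R,7S,10R)-6-[3-(tert-butyldimethylsilyloxy)propyl]-7-(2-hydroxypropan-2-yl)-6,10-dimethyl-3-[(Z)-prop-1-enyl]-1-oxaspiro[4.5]decan-2-one (C3 epimers) | O=C1O[C@@]2(CC1/C=C\C)[C@H](C)CC[C@H](C(C)(C)O)[C@@]2(C)CCCO[Si](C)(C)C(C)(C)C | intermediate
15 | methyl 3-oxopentanoate | CCC(=O)CC(=O)OC | starting material
16 | methyl 2-diazo-3-oxopentanoate | CCC(=O)C(=[N+]=[N-])C(=O)OC | intermediate
17 | methyl (3Z)-3-(tert-butyldimethylsilyloxy)-2-diazopent-3-enoate | C/C=C(\O[Si](C)(C)C(C)(C)C)C(=[N+]=[N-])C(=O)OC | intermediate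
18 | dilithium alkoxide dienolate of 14 | [Li+].[Li+].[O-]C1=C(/C=C\C)C[C@]2(O1)[C@H](C)CC[C@H](C(C)(C)[O-])[C@@]2(C)CCCO[Si](C)(C)C(C)(C)C | intermediate (not isolated)
19 | (5S,6R,7S,10R)-6-[3-(tert-butyldimethylsilyloxy)propyl]-6,10-dimethyl-3-[(Z)-prop-1-enyl]-2-(trimethylsilyloxy)-7-[2-(trimethylsilyloxy)propan-2-yl]-1-oxaspiro[4.5]dec-2-ene | C[Si](C)(C)OC1=C(/C=C\C)C[C@]2(O1)[C@H](C)CC[C@H](C(C)(C)O[Si](C)(C)C)[C@@]2(C)CCCO[Si](C)(C)C(C)(C)C | intermediate
20 | cis-divinylcyclopropane (cyclopropane from the carbenoid carbon and the propenyl alkene of 19; ring relative configuration not defined) | COC(=O)C1(/C(O[Si](C)(C)C(C)(C)C)=C/C)C(C)C1C1=C(O[Si](C)(C)C)O[C@@]2(C1)[C@H](C)CC[C@H](C(C)(C)O[Si](C)(C)C)[C@@]2(C)CCCO[Si](C)(C)C(C)(C)C | intermediate (not isolated)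
21 | methyl (1S,2R,3S,6R)-7'-(tert-butyldimethylsilyloxy)-2-[3-(tert-butyldimethylsilyloxy)propyl]-2,5',6,8'-tetramethyl-8a'-(trimethylsilyloxy)-3-[2-(trimethylsilyloxy)propan-2-yl]-3',5',8',8a'-tetrahydrospiro[cyclohexane-1,2'-cyclohepta[b]furan]-6'-carboxylate (mixture at C5', C8', C8a') | COC(=O)C1=C(O[Si](C)(C)C(C)(C)C)C(C)C2(O[Si](C)(C)C)O[C@@]3(CC2=CC1C)[C@H](C)CC[C@H](C(C)(C)O[Si](C)(C)C)[C@@]3(C)CCCO[Si](C)(C)C(C)(C)C | intermediate
22 | methyl (1S,2R,3S,6R)-2-[3-(tert-butyldimethylsilyloxy)propyl]-2,5',6,8'-tetramethyl-7'-oxo-8a'-(trimethylsilyloxy)-3-[2-(trimethylsilyloxy)propan-2-yl]-8',8a'-dihydro-3'H,7'H-spiro[cyclohexane-1,2'-cyclohepta[b]furan]-6'-carboxylate | COC(=O)C1=C(C)C=C2C[C@]3(OC2(O[Si](C)(C)C)C(C)C1=O)[C@H](C)CC[C@H](C(C)(C)O[Si](C)(C)C)[C@@]3(C)CCCO[Si](C)(C)C(C)(C)C | intermediate (not isolated)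
23 | methyl (1S,2R,3S,6R)-2-(3-hydroxypropyl)-3-(2-hydroxypropan-2-yl)-2,5',6,8'-tetramethyl-7'-oxo-3'H,7'H-spiro[cyclohexane-1,2'-cyclohepta[b]furan]-6'-carboxylate | COC(=O)c1c(C)cc2c(c(C)c1=O)O[C@@]1(C2)[C@H](C)CC[C@H](C(C)(C)O)[C@@]1(C)CCCO | intermediate
24 | methyl (1S,2R,3S,6R)-3-(2-hydroxypropan-2-yl)-2,5',6,8'-tetramethyl-7'-oxo-2-(3-oxopropyl)-3'H,7'H-spiro[cyclohexane-1,2'-cyclohepta[b]furan]-6'-carboxylate | COC(=O)c1c(C)cc2c(c(C)c1=O)O[C@@]1(C2)[C@H](C)CC[C@H](C(C)(C)O)[C@@]1(C)CCC=O | intermediate (not isolated)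
25 | 3-[(1S,2R,3S,6R)-3-(2-hydroxypropan-2-yl)-6'-(methoxycarbonyl)-2,5',6,8'-tetramethyl-7'-oxo-3'H,7'H-spiro[cyclohexane-1,2'-cyclohepta[b]furan]-2-yl]propanoic acid | COC(=O)c1c(C)cc2c(c(C)c1=O)O[C@@]1(C2)[C@H](C)CC[C@H](C(C)(C)O)[C@@]1(C)CCC(=O)O | target

**Step count and risks**

Total steps: 13. Longest linear sequence: 11 steps from (S)-carvone (steps 1–7 and 10–13); steps 8 and 9 make the diazo partner.

Step 11 is the most likely to fail. The electron-rich siloxy diene may undergo vinylogous alkylation or a formal [3+2] reaction instead of cyclopropanation, and the inward siloxy group may slow the Cope shift. The fallback sets out from diene 19 and replaces the carbenoid by an oxyallyl cation. Bromination of 15 with two equivalents of Br2 gives methyl 2,4-dibromo-3-oxopentanoate F3. Reduction of F3 with Zn(Cu) couple in the presence of 19 gives, by oxyallyl cation [4+3] cycloaddition, the cycloheptenone β-keto ester silyl ketal F4. DDQ followed by HF·pyridine, as in step 12, dehydrogenates and aromatises F4, and the route is rejoined at 23.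

Step 7 is the second risk. The epoxide CH2 is flanked by a quaternary and a tertiary carbon, and the dienediolate could react through its γ-carbon.

Step 2 is the third risk, because a tetrasubstituted enolate is alkylated with an unactivated primary iodide. The fallback sets out from 3 and uses a more reactive electrophile. Enolate allylation with allyl bromide, with the same facial bias, gives (5R,6R)-6-allyl-2,6-dimethyl-5-(prop-1-en-2-yl)cyclohex-2-en-1-one F1. Hydroboration of the monosubstituted alkene with disiamylborane and NaBO3·4H2O oxidation gives (5R,6R)-6-(3-hydroxypropyl)-2,6-dimethyl-5-(prop-1-en-2-yl)cyclohex-2-en-1-one F2. Silylation with TBSCl and imidazole returns to 6.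

Further compounds
F1 | step 2 | (5R,6R)-6-allyl-2,6-dimethyl-5-(prop-1-en-2-yl)cyclohex-2-en-1-one | O=C1C(C)=CC[C@H](C(C)=C)[C@@]1(C)CC=C
F2 | step 2 | (5R,6R)-6-(3-hydroxypropyl)-2,6-dimethyl-5-(prop-1-en-2-yl)cyclohex-2-en-1-one | O=C1C(C)=CC[C@H](C(C)=C)[C@@]1(C)CCCO
F3 | step 11 | methyl 2,4-dibromo-3-oxopentanoate | CC(Br)C(=O)C(Br)C(=O)OC
F4 | step 11 | methyl (1S,2R,3S,6R)-2-[3-(tert-butyldimethylsilyloxy)propyl]-2,5',6,8'-tetramethyl-7'-oxo-8a'-(trimethylsilyloxy)-3-[2-(trimethylsilyloxy)propan-2-yl]-3',5',6',7',8',8a'-hexahydrospiro[cyclohexane-1,2'-cyclohepta[b]furan]-6'-carboxylate | COC(=O)C1C(=O)C(C)C2(O[Si](C)(C)C)O[C@@]3(CC2=CC1C)[C@H](C)CC[C@H](C(C)(C)O[Si](C)(C)C)[C@@]3(C)CCCO[Si](C)(C)C(C)(C)C
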